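**Plan**
Retrosynthesis: the enal is cut at its Cα=Cβ double bond (Wittig), leading back to a C7 aldehyde and then a C7 ester. The benzene ring is taken back to a cyclohex-2-enone (C5-OH becomes C5=O), and the dioxane ring is cut at O4-C4a and O1-C2 in one operation.
Enabling feature: the heterocycle O1-C2(aryl)-C3(CH2OH)-O4-C4a-C8a is fused to an arene oxygenated on the three contiguous carbons C8a, C4a and C5, and only the C5 oxygen is unalkylated. C8a/C4a/C5 therefore correspond to C1/C2/C3 of a mirror-symmetric 5-carboxycyclohexane-1,3-dione with a carbene at C2, and C2-C3-O4 corresponds to a trans aryl epoxide.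
Forward: two three-step branches give the silylated epoxide and the diazodione. Their union closes the dioxene ring onto the existing carbocycle (step 7), the carbocycle is dehydrogenated to the arene (step 8), the ester is taken to the aldehyde and extended by two carbons (steps 9-11), and the silyl ether is removed last.
Stereochemistry: C2 and C3 both come from a Sharpless epoxidation with L-(+)-tartrate. C3 keeps its C-O bond to the end, C2 exchanges its oxygen with retention in step 7, and the E-alkene comes from a stabilised ylide.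

Key step: step 7

Remark: all bicyclic compounds, aromatic or not, are numbered as 1,4-benzodioxines (O1, C2, C3, O4, C4a, C5-C8, C8a). The 1,3-diones are drawn in the diketo form although they are largely enolised.

Step 1
Reactants: 1 (E)-3,4,5-trimethoxycinnamic acid
Product: 3 (E)-3-(3,4,5-trimethoxyphenyl)prop-2-en-1-ol, via mixed ethyl carbonic anhydride 2 (not isolated)
Conditions: ClCO2Et, Et3N, THF, -10 °C; then NaBH4, THF-H2O, 0 °C to rt
Reagents that add atoms: ethyl chloroformate, CCOC(=O)Cl (its atoms are carried by 2 only)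
Why: Borohydride reduction of a mixed carbonic anhydride attacks the activated acyl carbon in a 1,2 sense much faster than the conjugated alkene, so the E-olefin should survive, which is not assured with LiAlH4.

Step 2
Reactants: 3 (E)-3-(3,4,5-trimethoxyphenyl)prop-2-en-1-ol
Product: 4 [(2S,3S)-3-(3,4,5-trimethoxyphenyl)oxiran-2-yl]methanol
Conditions: Ti(OiPr)4 (10 mol %), L-(+)-DIPT (13 mol %), anhydrous TBHP, 4 Å MS, CH2Cl2, -25 °C; basic work-up (NaOH in brine)
Reagents that add atoms: tert-butyl hydroperoxide, CC(C)(C)OO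
Why: In the Katsuki-Sharpless asymmetric epoxidation the L-(+)-tartrate titanium complex delivers oxygen to the face of the E-allylic alcohol that gives the (2S,3S)-trans-epoxide, which sets both stereocentres of the target, and the catalytic low-temperature sieve protocol limits titanium-promoted opening of the electron-rich benzylic epoxide.

Step 3
Reactants: 4 [(2S,3S)-3-(3,4,5-trimethoxyphenyl)oxiran-2-yl]methanol
Product: 5 tert-butyl(dimethyl){[(2S,3S)-3-(3,4,5-trimethoxyphenyl)oxiran-2-yl]methoxy}silane
Conditions: TBSCl, imidazole, CH2Cl2, 0 °C to rt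
Reagents that add atoms: tert-butyldimethylsilyl chloride, CC(C)(C)[Si](C)(C)Cl
Why: Imidazole-promoted silylation of a primary alcohol runs under non-acidic conditions that spare the epoxide, and it masks the hydroxyl group that would otherwise undergo O-H insertion with the carbene in step 7.

Step 4
Reactants: 6 3,5-dihydroxybenzoic acid
Product: 7 3,5-dioxocyclohexane-1-carboxylic acid
Conditions: H2 (ca. 100 bar), Raney Ni, aq NaOH (2 equiv), 50 °C; then conc. HCl to pH 1, 0 °C
Reagents that add atoms: none
Why: In this partial hydrogenation of a resorcinol as its phenolate (the dihydroresorcinol reduction), uptake stops after one equivalent of H2 because the product is held as the reduction-resistant 1,3-dione enolate, and the carboxylate is inert.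

Step 5
Reactants: 7 3,5-dioxocyclohexane-1-carboxylic acid
Product: 9 methyl 3,5-dioxocyclohexane-1-carboxylate, via methyl enol ether ester 8 (not isolated)
Conditions: MeOH, cat. H2SO4, reflux; concentrate; then 1 M aq HCl-THF, rt
Reagents that add atoms: methanol, CO
Why: Fischer esterification also converts the acidic dione into its methyl enol ether 8, but dilute aqueous acid hydrolyses this vinylogous ester far faster than the saturated methyl ester, so the two-stage protocol should give 9 selectively.

Step 6
Reactants: 9 methyl 3,5-dioxocyclohexane-1-carboxylate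
Product: 10 methyl 4-diazo-3,5-dioxocyclohexane-1-carboxylate
Conditions: p-ABSA, Et3N, MeCN, 0 °C to rt
Reagents that add atoms: 4-acetamidobenzenesulfonyl azide, CC(=O)Nc1ccc(cc1)S(=O)(=O)N=[N+]=[N-]
Why: Regitz diazo transfer occurs at the C4 methylene flanked by both carbonyl groups, which a tertiary amine fully deprotonates, whereas the ester α-carbon is far too weakly acidic to compete.

Step 7
Reactants: 5 tert-butyl(dimethyl){[(2S,3S)-3-(3,4,5-trimethoxyphenyl)oxiran-2-yl]methoxy}silane; 10 methyl 4-diazo-3,5-dioxocyclohexane-1-carboxylate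
Product: 11 methyl (2S,3S)-3-[(tert-butyldimethylsilyloxy)methyl]-5-oxo-2-(3,4,5-trimethoxyphenyl)-2,3,5,6,7,8-hexahydro-1,4-benzodioxine-7-carboxylate (trans at C2/C3; C7 epimer mixture)
Conditions: [CpRu(MeCN)3]PF6 (5 mol %), 1,10-phenanthroline (5 mol %), CH2Cl2, 60 °C (sealed vessel), 10 (1.5 equiv) added slowly by syringe pump
Reagents that add atoms: none
Why: The CpRu(phen) fragment expels N2 from 10 to give an electrophilic carbene at the future C4a; the epoxide oxygen of 5 adds to it (C4a-O4 bond), the resulting oxonium ylide loosens its benzylic C2-O bond, and one enolate oxygen of the dione collapses onto C2 (O1-C2 bond) with release of the catalyst. The closest known reaction type is the CpRu/phenanthroline-catalysed three-atom insertion ([3+3] condensation) of α-diazo-β-dicarbonyl carbenes into epoxides, which gives 1,4-dioxenes by SN1-like opening with retention. The one new ring, the six-membered dioxene O1-C2-C3-O4-C4a-C8a, closes in an endo sense at the epoxide carbon: the carbocycle holds nucleophile O1 and leaving group O4 cis on the same C8a=C4a unit, so backside SN2 attack is geometrically excluded and closure is a front-side capture within a contact ion pair. C3 never breaks its C-O bond and keeps the Sharpless configuration, C2 is re-bonded on the face that O4 has just left (retention, trans-epoxide to trans-dioxene, which is also the diequatorial thermodynamic isomer), and the new C7 centre forms without control but is destroyed in step 8. The step needs exclusive cleavage of the benzylic C-O bond, secured by the cation-stabilising trimethoxyphenyl group at C2 and the inductively destabilising CH2OTBS group at C3, while the mirror symmetry of 10 makes its two carbonyl oxygens equivalent, so only one constitutional isomer can arise and the untouched carbonyl is left at C5. Chemoselectivity against oxygen-atom transfer from the epoxide, attack on the electron-rich arene and O-H insertion is addressed by the mild Ru carbene, the slow addition of 10 and the silyl ether.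

Step 8
Reactants: 11 methyl (2S,3S)-3-[(tert-butyldimethylsilyloxy)methyl]-5-oxo-2-(3,4,5-trimethoxyphenyl)-2,3,5,6,7,8-hexahydro-1,4-benzodioxine-7-carboxylate
Product: 14 methyl (2S,3S)-3-[(tert-butyldimethylsilyloxy)methyl]-5-hydroxy-2-(3,4,5-trimethoxyphenyl)-2,3-dihydro-1,4-benzodioxine-7-carboxylate, via TMS dienol ether 12 (not isolated), via cross-conjugated cyclohexadienone 13 (not isolated)
Conditions: LiHMDS (1.1 equiv), TMSCl, THF, -78 to 0 °C; concentrate; Pd(OAc)2 (1.05 equiv), MeCN, rt
Reagents that add atoms: chlorotrimethylsilane, C[Si](C)(C)Cl (its silyl group is carried by 12 only)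
Why: In this Saegusa-Ito dehydrogenation, kinetic deprotonation of the vinylogous ester at the α' carbon C6 and silylation give 12, Pd(II) adds at C6 and β-hydride elimination of C7-H gives dienone 13, which tautomerises irreversibly to the phenol, so the C7 epimer mixture is erased while C2 and C3 are untouched.

Step 9
Reactants: 14 methyl (2S,3S)-3-[(tert-butyldimethylsilyloxy)methyl]-5-hydroxy-2-(3,4,5-trimethoxyphenyl)-2,3-dihydro-1,4-benzodioxine-7-carboxylate
Product: 15 (2S,3S)-3-[(tert-butyldimethylsilyloxy)methyl]-7-(hydroxymethyl)-2-(3,4,5-trimethoxyphenyl)-2,3-dihydro-1,4-benzodioxin-5-ol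
Conditions: DIBAL-H (3.5 equiv), CH2Cl2, -78 to 0 °C; aq Rochelle salt
Reagents that add atoms: none
Why: DIBAL-H reduces the aromatic ester to the benzylic alcohol after the first equivalent has been consumed by the phenol as its aluminium phenoxide, and the silyl ether and aryl ethers are inert at low temperature.

Step 10
Reactants: 15 (2S,3S)-3-[(tert-butyldimethylsilyloxy)methyl]-7-(hydroxymethyl)-2-(3,4,5-trimethoxyphenyl)-2,3-dihydro-1,4-benzodioxin-5-ol
Product: 16 (2S,3S)-3-[(tert-butyldimethylsilyloxy)methyl]-5-hydroxy-2-(3,4,5-trimethoxyphenyl)-2,3-dihydro-1,4-benzodioxine-7-carbaldehyde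
Conditions: activated MnO2 (excess), CH2Cl2, rt
Reagents that add atoms: none
Why: Activated MnO2 oxidises the benzylic alcohol, the only free alcohol and one activated by the para oxygen O4, stops at the aldehyde, and works under neutral heterogeneous conditions that a meta phenol should tolerate.

Step 11
Reactants: 16 (2S,3S)-3-[(tert-butyldimethylsilyloxy)methyl]-5-hydroxy-2-(3,4,5-trimethoxyphenyl)-2,3-dihydro-1,4-benzodioxine-7-carbaldehyde
Product: 17 (E)-3-{(2S,3S)-3-[(tert-butyldimethylsilyloxy)methyl]-5-hydroxy-2-(3,4,5-trimethoxyphenyl)-2,3-dihydro-1,4-benzodioxin-7-yl}prop-2-enal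
Conditions: Ph3P=CHCHO (1.3 equiv), toluene, 80 °C
Reagents that add atoms: (triphenylphosphoranylidene)acetaldehyde, O=CC=P(c1ccccc1)(c1ccccc1)c1ccccc1
Why: Wittig olefination with the stabilised formylmethylene ylide gives the E-enal, and the ylide is too weakly basic to be quenched by the free phenol.

Step 12
Reactants: 17 (E)-3-{(2S,3S)-3-[(tert-butyldimethylsilyloxy)methyl]-5-hydroxy-2-(3,4,5-trimethoxyphenyl)-2,3-dihydro-1,4-benzodioxin-7-yl}prop-2-enal
Product: 18 (E)-3-[(2S,3S)-5-hydroxy-3-(hydroxymethyl)-2-(3,4,5-trimethoxyphenyl)-2,3-dihydro-1,4-benzodioxin-7-yl]prop-2-enal (target CNP0241953.1)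
Conditions: HF·pyridine, THF-pyridine, 0 °C to rt
Reagents that add atoms: none
Why: Fluoride-driven cleavage of the primary TBS ether under buffered, mildly acidic conditions should leave the enal, the phenol and the two ether-bound stereocentres unchanged.

**Compound list**
1 | (E)-3,4,5-trimethoxycinnamic acid | COc1cc(/C=C/C(=O)O)cc(OC)c1OC | starting material
2 | ethyl carbonic (E)-3,4,5-trimethoxycinnamic anhydride | CCOC(=O)OC(=O)/C=C/c1cc(OC)c(OC)c(OC)c1 | intermediate
3 | (E)-3-(3,4,5-trimethoxyphenyl)prop-2-en-1-ol | COc1cc(/C=C/CO)cc(OC)c1OC | intermediate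
4 | [(2S,3S)-3-(3,4,5-trimethoxyphenyl)oxiran-2-yl]methanol | COc1cc([C@@H]2O[C@H]2CO)cc(OC)c1OC | intermediate
5 | tert-butyl(dimethyl){[(2S,3S)-3-(3,4,5-trimethoxyphenyl)oxiran-2-yl]methoxy}silane | COc1cc([C@@H]2O[C@H]2CO[Si](C)(C)C(C)(C)C)cc(OC)c1OC | intermediate
6 | 3,5-dihydroxybenzoic acid | OC(=O)c1cc(O)cc(O)c1 | starting material
7 | 3,5-dioxocyclohexane-1-carboxylic acid | OC(=O)C1CC(=O)CC(=O)C1 | intermediate
8 | methyl 3-methoxy-5-oxocyclohex-3-ene-1-carboxylate (racemic) | COC(=O)C1CC(=O)C=C(OC)C1 | intermediate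
9 | methyl 3,5-dioxocyclohexane-1-carboxylate | COC(=O)C1CC(=O)CC(=O)C1 | intermediate
10 | methyl 4-diazo-3,5-dioxocyclohexane-1-carboxylate | COC(=O)C1CC(=O)C(=[N+]=[N-])C(=O)C1 | intermediate
11 | methyl (2S,3S)-3-[(tert-butyldimethylsilyloxy)methyl]-5-oxo-2-(3,4,5-trimethoxyphenyl)-2,3,5,6,7,8-hexahydro-1,4-benzodioxine-7-carboxylate (C7 epimer mixture) | COc1cc([C@@H]2OC3=C(O[C@H]2CO[Si](C)(C)C(C)(C)C)C(=O)CC(C(=O)OC)C3)cc(OC)c1OC | intermediate
12 | methyl (2S,3S)-3-[(tert-butyldimethylsilyloxy)methyl]-2-(3,4,5-trimethoxyphenyl)-5-(trimethylsilyloxy)-2,3,7,8-tetrahydro-1,4-benzodioxine-7-carboxylate (C7 epimer mixture) | COc1cc([C@@H]2OC3=C(O[C@H]2CO[Si](C)(C)C(C)(C)C)C(O[Si](C)(C)C)=CC(C(=O)OC)C3)cc(OC)c1OC | intermediate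
13 | methyl (2S,3S)-3-[(tert-butyldimethylsilyloxy)methyl]-5-oxo-2-(3,4,5-trimethoxyphenyl)-2,3,5,8-tetrahydro-1,4-benzodioxine-7-carboxylate | COc1cc([C@@H]2OC3=C(O[C@H]2CO[Si](C)(C)C(C)(C)C)C(=O)C=C(C(=O)OC)C3)cc(OC)c1OC | intermediate
14 | methyl (2S,3S)-3-[(tert-butyldimethylsilyloxy)methyl]-5-hydroxy-2-(3,4,5-trimethoxyphenyl)-2,3-dihydro-1,4-benzodioxine-7-carboxylate | COc1cc([C@@H]2Oc3cc(C(=O)OC)cc(O)c3O[C@H]2CO[Si](C)(C)C(C)(C)C)cc(OC)c1OC | intermediate
15 | (2S,3S)-3-[(tert-butyldimethylsilyloxy)methyl]-7-(hydroxymethyl)-2-(3,4,5-trimethoxyphenyl)-2,3-dihydro-1,4-benzodioxin-5-ol | COc1cc([C@@H]2Oc3cc(CO)cc(O)c3O[C@H]2CO[Si](C)(C)C(C)(C)C)cc(OC)c1OC | intermediate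
16 | (2S,3S)-3-[(tert-butyldimethylsilyloxy)methyl]-5-hydroxy-2-(3,4,5-trimethoxyphenyl)-2,3-dihydro-1,4-benzodioxine-7-carbaldehyde | COc1cc([C@@H]2Oc3cc(C=O)cc(O)c3O[C@H]2CO[Si](C)(C)C(C)(C)C)cc(OC)c1OC | intermediate
17 | (E)-3-{(2S,3S)-3-[(tert-butyldimethylsilyloxy)methyl]-5-hydroxy-2-(3,4,5-trimethoxyphenyl)-2,3-dihydro-1,4-benzodioxin-7-yl}prop-2-enal | COc1cc([C@@H]2Oc3cc(/C=C/C=O)cc(O)c3O[C@H]2CO[Si](C)(C)C(C)(C)C)cc(OC)c1OC | intermediate
18 | (E)-3-[(2S,3S)-5-hydroxy-3-(hydroxymethyl)-2-(3,4,5-trimethoxyphenyl)-2,3-dihydro-1,4-benzodioxin-7-yl]prop-2-enal | COc1cc([C@@H]2Oc3cc(/C=C/C=O)cc(O)c3O[C@H]2CO)cc(OC)c1OC | target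

**Totals**
Total step count: 12.
Longest linear sequence: 9 steps (steps 1-3 and 7-12). The diazodione branch (steps 4-6 and 7-12) is equally long.

**Steps most likely to fail**

Step 7.
- What may go wrong:
  - Transfer of the epoxide oxygen to the carbene, which deoxygenates the epoxide.
  - Lewis-acid-type rearrangement of the electron-rich epoxide before it meets the carbene.
  - Wolff-type ring contraction of the cyclic diazodione.
  - Separation of the ion pair, with loss of retention at C2.
- Fallback: it sets out from 5 (together with 10) and comes back at 11. The same two bonds are made one after the other.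
  - Methanol with a trace of PPTS at 0 °C opens the epoxide at its benzylic carbon (acid-catalysed benzylic solvolysis, mainly with inversion). This gives (1R,2S)-3-(tert-butyldimethylsilyloxy)-1-methoxy-1-(3,4,5-trimethoxyphenyl)propan-2-ol F1, in which the C3-O bond and its configuration are untouched.
  - Rh2(OAc)4-catalysed O-H insertion of the carbene from 10 into this free secondary alcohol forms C4a-O4. The product is methyl 4-{[(1R,2S)-3-(tert-butyldimethylsilyloxy)-1-methoxy-1-(3,4,5-trimethoxyphenyl)propan-2-yl]oxy}-3,5-dioxocyclohexane-1-carboxylate F2.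
  - Catalytic camphorsulfonic acid in toluene over 5 Å sieves ionises the benzylic methyl ether, and the enol oxygen closes O1-C2. This closure is reversible, so it should funnel the material to the trans isomer 11 whatever the configuration of the methoxy-bearing carbon.

Step 8.
- What may go wrong:
  - Enolisation at the ester α-carbon or at the γ position instead of C6.
  - Protodesilylation back to the enone before palladium engages.
  - Ionisation of the acid-labile vinylogous C2-O1 bond by the acetic acid released.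
- Fallback: it sets out from 11 and comes back at 14. The palladium dehydrogenation is replaced by placing a leaving group at C6 and eliminating it.
  - The lithium enolate of 11 (LiHMDS, THF, -78 °C) is quenched with PhSeBr. Selenium should enter anti to the ester, hence syn to C7-H, to give methyl (2S,3S)-3-[(tert-butyldimethylsilyloxy)methyl]-5-oxo-6-(phenylselanyl)-2-(3,4,5-trimethoxyphenyl)-2,3,5,6,7,8-hexahydro-1,4-benzodioxine-7-carboxylate F3.
  - H2O2 with pyridine in CH2Cl2 at 0 °C gives the corresponding selenoxide, the 6-(benzeneseleninyl) ketone F4.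
  - F4 undergoes syn elimination below room temperature to dienone 13, which tautomerises to 14.

Step 11.
- What may go wrong:
  - Sluggish addition of the stabilised ylide to the electron-rich aldehyde.
  - A second olefination of the product enal, so the chain grows by more than two carbons.
- Fallback: it sets out from 16 and comes back at 17. It uses an olefination that cannot repeat, followed by redox adjustment.
  - Horner-Wadsworth-Emmons reaction with triethyl phosphonoacetate under Masamune-Roush conditions (LiCl, DBU, MeCN) gives ethyl (E)-3-{(2S,3S)-3-[(tert-butyldimethylsilyloxy)methyl]-5-hydroxy-2-(3,4,5-trimethoxyphenyl)-2,3-dihydro-1,4-benzodioxin-7-yl}prop-2-enoate F5.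
  - DIBAL-H in CH2Cl2 at -78 °C reduces it to (2S,3S)-3-[(tert-butyldimethylsilyloxy)methyl]-7-[(E)-3-hydroxyprop-1-enyl]-2-(3,4,5-trimethoxyphenyl)-2,3-dihydro-1,4-benzodioxin-5-ol F6.
  - MnO2 oxidises the allylic alcohol to 17.

**Further compounds**
F1 | step 7 | (1R,2S)-3-(tert-butyldimethylsilyloxy)-1-methoxy-1-(3,4,5-trimethoxyphenyl)propan-2-ol | COc1cc([C@@H](OC)[C@@H](O)CO[Si](C)(C)C(C)(C)C)cc(OC)c1OC
F2 | step 7 | methyl 4-{[(1R,2S)-3-(tert-butyldimethylsilyloxy)-1-methoxy-1-(3,4,5-trimethoxyphenyl)propan-2-yl]oxy}-3,5-dioxocyclohexane-1-carboxylate | COc1cc([C@@H](OC)[C@@H](OC2C(=O)CC(C(=O)OC)CC2=O)CO[Si](C)(C)C(C)(C)C)cc(OC)c1OC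
F3 | step 8 | methyl (2S,3S)-3-[(tert-butyldimethylsilyloxy)methyl]-5-oxo-6-(phenylselanyl)-2-(3,4,5-trimethoxyphenyl)-2,3,5,6,7,8-hexahydro-1,4-benzodioxine-7-carboxylate | COc1cc([C@@H]2OC3=C(O[C@H]2CO[Si](C)(C)C(C)(C)C)C(=O)C([Se]c4ccccc4)C(C(=O)OC)C3)cc(OC)c1OC
F4 | step 8 | methyl (2S,3S)-6-(benzeneseleninyl)-3-[(tert-butyldimethylsilyloxy)methyl]-5-oxo-2-(3,4,5-trimethoxyphenyl)-2,3,5,6,7,8-hexahydro-1,4-benzodioxine-7-carboxylate | COc1cc([C@@H]2OC3=C(O[C@H]2CO[Si](C)(C)C(C)(C)C)C(=O)C([Se](=O)c4ccccc4)C(C(=O)OC)C3)cc(OC)c1OC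
F5 | step 11 | ethyl (E)-3-{(2S,3S)-3-[(tert-butyldimethylsilyloxy)methyl]-5-hydroxy-2-(3,4,5-trimethoxyphenyl)-2,3-dihydro-1,4-benzodioxin-7-yl}prop-2-enoate | COc1cc([C@@H]2Oc3cc(/C=C/C(=O)OCC)cc(O)c3O[C@H]2CO[Si](C)(C)C(C)(C)C)cc(OC)c1OC
F6 | step 11 | (2S,3S)-3-[(tert-butyldimethylsilyloxy)methyl]-7-[(E)-3-hydroxyprop-1-enyl]-2-(3,4,5-trimethoxyphenyl)-2,3-dihydro-1,4-benzodioxin-5-ol | COc1cc([C@@H]2Oc3cc(/C=C/CO)cc(O)c3O[C@H]2CO[Si](C)(C)C(C)(C)C)cc(OC)c1OC
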